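**Retrosynthetic overview**
- Last C–C bond: aryl ketone **20** from a hindered methyl ester (**18**) plus 3-(TBSO)phenyllithium. The homoprenyl chain comes from a C4–CO2H by reduction, bromination and a methallyl cuprate coupling.
- Key disconnection: C3–C4 plus the isopropenyl group, made together by a photoredox radical-cation Ireland–Claisen of allylic ester **13**. This sets two contiguous stereocentres next to the pre-formed quaternary Cq.
- Cq comes from (S)-Roche ester (**1**) by self-regeneration of the stereocentre through a transient pivaldehyde dioxanone (the only ring, opened again at step 4); the other stereocentres follow from Cq.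

Assumptions (one line): acetalisation gives the 2,5-trans dioxanone and the enolate is alkylated anti to t-Bu; the Claisen proceeds through a chair TS from the Z-silyl ketene acetal and E-allylic alkene, with A(1,3)-strain facial bias from Cq giving (3S,4S).

---

**Step 1**
Reactants: 1 methyl (2S)-3-hydroxy-2-methylpropanoate (Roche ester)
Product: 2 (2S)-3-hydroxy-2-methylpropanoic acid
Conditions: LiOH, THF/H2O, 25 °C; then HCl
Reagents that add atoms: LiOH (O[Li]); water (O)
Why: Saponification leaves the stereocentre untouched.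

**Step 2**
Reactants: 2; 3 pivaldehyde
Product: 4 2-tert-butyl-5-methyl-1,3-dioxan-4-one (t-Bu and Me trans, from (S)-2)
Conditions: TsOH (cat.), pentane, Dean–Stark, reflux
Reagents that add atoms: pivaldehyde (3, CC(C)(C)C=O)
Why: Acetalisation of the β-hydroxy acid gives the thermodynamic diequatorial (trans) acetal, the template for self-regeneration of the stereocentre.

**Step 3**
Reactants: 4; 5 prenyl bromide
Product: 6 2-tert-butyl-5-methyl-5-(3-methylbut-2-enyl)-1,3-dioxan-4-one (prenyl anti to t-Bu)
Conditions: LDA, THF, –78 °C; then 5, –78 → –40 °C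
Reagents that add atoms: prenyl bromide (5, CC(C)=CCBr)
Why: Seebach enolate alkylation, with the electrophile entering anti to t-Bu, builds the quaternary Cq stereocentre from the Roche centre.

**Step 4**
Reactants: 6
Product: 7 methyl (2S)-2-(hydroxymethyl)-2,5-dimethylhex-4-enoate
Conditions: MeOH, HC(OMe)3, TsOH (cat.), 50 °C
Reagents that add atoms: methanol (CO)
Why: Acid-catalysed transacetalisation and methanolysis releases the hydroxy ester and t-BuCH(OMe)2 without touching the quaternary centre.

**Step 5**
Reactants: 7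
Product: 8 methyl (2S)-2-formyl-2,5-dimethylhex-4-enoate
Conditions: Dess–Martin periodinane, NaHCO3, CH2Cl2, 25 °C
Reagents that add atoms: none
Why: The α-quaternary aldehyde has no α-H, so it cannot epimerise; this is a standard alcohol oxidation.

**Step 6**
Reactants: 8; 9 triethyl 2-phosphonopropionate
Product: 10 EtO2C–C(CH3)=CH–C*(CH3)(CO2CH3)(CH2CH=C(CH3)2), E-alkene
Conditions: LiCl, DBU, MeCN, 25 °C (Masamune–Roush HWE)
Reagents that add atoms: 9 (CCOC(=O)C(C)P(=O)(OCC)OCC)
Why: The stabilised phosphonate gives the E-trisubstituted enoate (Horner–Wadsworth–Emmons).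

**Step 7**
Reactants: 10
Product: 11 (E)-HOCH2–C(CH3)=CH–C*(CH3)(CO2CH3)(CH2CH=C(CH3)2)
Conditions: DIBAL-H (2.2 equiv), CH2Cl2, –78 °C
Reagents that add atoms: none
Why: The unhindered conjugated ethyl ester is reduced in preference to the neopentyl methyl ester on the quaternary carbon.

**Step 8**
Reactants: 11; 12 5-methylhex-4-enoic acid
Product: 13 allylic ester (CH3)2C=CHCH2CH2C(=O)O–CH2–C(CH3)=CH–C*(CH3)(CO2CH3)(CH2CH=C(CH3)2)
Conditions: EDC·HCl, DMAP, CH2Cl2, 0 → 25 °C
Reagents that add atoms: 12 (CC(C)=CCCC(=O)O)
Why: Steglich esterification of a primary allylic alcohol.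

**Step 9**
Reactants: 13
Product: 14 OC(=O)[C@@H](CC=C(C)C)[C@@H](C(=C)C)[C@](C)(CC=C(C)C)C(=O)OC
Conditions: LDA, THF/HMPA (4:1), –78 °C; TBSCl; then Mes-Acr+ BF4– (2 mol %), 455 nm LEDs, CH2Cl2, 25 °C; then 1 M HCl/THF
Reagents that add atoms: TBSCl (CC(C)(C)[Si](C)(C)Cl; silyl removed on work-up); water (O)
Why: An Ireland–Claisen rearrangement forms the C3–C4 bond and the isopropenyl group; the Z-silyl ketene acetal with the E-allylic alkene gives the syn pair through a chair TS, with facial bias from the quaternary allylic stereocentre.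
Proposed new method: The photoexcited acridinium oxidises the silyl ketene acetal (Eox about +0.7 V vs SCE) to its radical cation, which undergoes a [3,3] shift with a much lower barrier; Mes-Acr• then reduces the rearranged silyl-ester radical cation and closes the cycle. This allows a bond between a tertiary α-carbon and a neopentyl-type γ-carbon to form at room temperature. The closest known reactions are the thermal Ireland–Claisen and radical-cation Cope/Claisen shifts.

**Step 10**
Reactants: 14
Product: 15 OC[C@@H](CC=C(C)C)[C@@H](C(=C)C)[C@](C)(CC=C(C)C)C(=O)OC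
Conditions: i-BuOCOCl, N-methylmorpholine, THF, –15 °C; then NaBH4, MeOH, 0 °C
Reagents that add atoms: none
Why: The mixed anhydride is reduced selectively, leaving the alkenes and the hindered ester intact; no stereocentre is touched.

**Step 11**
Reactants: 15
Product: 16 BrC[C@@H](CC=C(C)C)[C@@H](C(=C)C)[C@](C)(CC=C(C)C)C(=O)OC
Conditions: CBr4, PPh3, CH2Cl2, 0 → 25 °C
Reagents that add atoms: CBr4 (BrC(Br)(Br)Br)
Why: Appel bromination of the primary alcohol.

**Step 12**
Reactants: 16; 17 2-methylallylmagnesium chloride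
Product: 18 C=C(C)CC[C@@H](CC=C(C)C)[C@@H](C(=C)C)[C@](C)(CC=C(C)C)C(=O)OC
Conditions: Li2CuCl4 (5 mol %), THF, –20 → 0 °C
Reagents that add atoms: 17 (C=C(C)C[Mg]Cl)
Why: Copper-catalysed SN2 coupling of the primary bromide with the symmetric methallyl Grignard installs the 3-methylbut-3-enyl chain with no regiochemical ambiguity.

**Step 13**
Reactants: 18; 19 1-bromo-3-(tert-butyldimethylsilyloxy)benzene
Product: 20 C=C(C)CC[C@@H](CC=C(C)C)[C@@H](C(=C)C)[C@](C)(CC=C(C)C)C(=O)c1cccc(O[Si](C)(C)C(C)(C)C)c1
Conditions: t-BuLi (2 equiv), THF, –78 °C; add 18, –78 → 0 °C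
Reagents that add atoms: 19 (CC(C)(C)[Si](C)(C)Oc1cccc(Br)c1)
Why: The aryllithium acylates the hindered ester; the product ketone is too hindered for over-addition, and Cq has no α-H to epimerise.

**Step 14**
Reactants: 20
Product: 21 target
Conditions: TBAF, THF, 0 °C
Reagents that add atoms: none
Why: Fluoride cleaves the aryl silyl ether and leaves the ketone and alkenes untouched.

---

**Compound list**
1 | methyl (2S)-3-hydroxy-2-methylpropanoate | OC[C@H](C)C(=O)OC | starting material
2 | (2S)-3-hydroxy-2-methylpropanoic acid | OC[C@H](C)C(=O)O | intermediate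
3 | pivaldehyde | CC(C)(C)C=O | starting material
4 | 2-tert-butyl-5-methyl-1,3-dioxan-4-one, t-Bu/Me trans | CC(C)(C)[C@H]1OC[C@H](C)C(=O)O1 | intermediate
5 | prenyl bromide | CC(C)=CCBr | starting material
6 | 5-methyl-5-prenyl-2-tert-butyl-1,3-dioxan-4-one | CC(C)(C)[C@H]1OC[C@](C)(CC=C(C)C)C(=O)O1 | intermediate
7 | methyl (2S)-2-(hydroxymethyl)-2,5-dimethylhex-4-enoate | OC[C@](C)(CC=C(C)C)C(=O)OC | intermediate
8 | methyl (2S)-2-formyl-2,5-dimethylhex-4-enoate | O=C[C@](C)(CC=C(C)C)C(=O)OC | intermediate
9 | triethyl 2-phosphonopropionate | CCOC(=O)C(C)P(=O)(OCC)OCC | starting material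
10 | E-enoate diester | CCOC(=O)/C(C)=C/[C@](C)(CC=C(C)C)C(=O)OC | intermediate
11 | E-allylic alcohol | OC/C(C)=C/[C@](C)(CC=C(C)C)C(=O)OC | intermediate
12 | 5-methylhex-4-enoic acid | CC(C)=CCCC(=O)O | starting material
13 | allylic ester | CC(C)=CCCC(=O)OC/C(C)=C/[C@](C)(CC=C(C)C)C(=O)OC | intermediate
14 | Claisen acid | OC(=O)[C@@H](CC=C(C)C)[C@@H](C(=C)C)[C@](C)(CC=C(C)C)C(=O)OC | intermediate
15 | primary alcohol | OC[C@@H](CC=C(C)C)[C@@H](C(=C)C)[C@](C)(CC=C(C)C)C(=O)OC | intermediate
16 | primary bromide | BrC[C@@H](CC=C(C)C)[C@@H](C(=C)C)[C@](C)(CC=C(C)C)C(=O)OC | intermediate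
17 | 2-methylallylmagnesium chloride | C=C(C)C[Mg]Cl | starting material
18 | methyl ester of the full carbon skeleton | C=C(C)CC[C@@H](CC=C(C)C)[C@@H](C(=C)C)[C@](C)(CC=C(C)C)C(=O)OC | intermediate
19 | 1-bromo-3-(TBSO)benzene | CC(C)(C)[Si](C)(C)Oc1cccc(Br)c1 | starting material
20 | TBS-protected ketone | C=C(C)CC[C@@H](CC=C(C)C)[C@@H](C(=C)C)[C@](C)(CC=C(C)C)C(=O)c1cccc(O[Si](C)(C)C(C)(C)C)c1 | intermediate
21 | target | C=C(C)CC[C@@H](CC=C(C)C)[C@@H](C(=C)C)[C@](C)(CC=C(C)C)C(=O)c1cccc(O)c1 | target

**Totals:** 14 steps; longest linear sequence 14 steps.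

**Three steps most likely to fail**
1. **Step 9 (proposed new step):** the radical-cation Claisen may give low yield or erode chair selectivity. *Fallback (known chemistry, different approach):* make the enoate from aldehyde 8 with Ph3P=CHCO2Et, add isopropenylMgBr/CuBr·SMe2 and trap the enolate with prenyl bromide. The quaternary centre directs the conjugate addition; reduce the unhindered ester selectively and rejoin at step 11.
2. **Step 13:** the neopentyl-type ester may not react with the aryllithium. *Fallback:* saponify with KOSiMe3, form the S-ethyl thioester, then run a Liebeskind–Srogl coupling with 3-(TBSO)phenylboronic acid (Pd/CuTC).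
3. **Step 12:** the hindered, β-branched bromide may couple poorly, or the methallyl Grignard may attack the ester.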